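**Retrosynthetic overview**

1. Ring atoms are called C1 (CH bonded to the chain), C2 (C=CH2), C3, C4, C5 (CHCH3) and C6 (C(CH3)2). The last disconnection is the ring C1–chain CH2 bond, formed by a phosphane-directed, copper-mediated SN2' coupling of a C22 alkylmagnesium bromide with a (3,3,4-trimethylcyclohex-1-enyl)methyl ester. This is possible because C1 is the allylic terminus of the exocyclic C2=CH2 unit: the bond can be made at the γ-carbon of an endocyclic C1=C2–CH2–O allyl system, with the double bond moving into the exocyclic position.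
2. Chain: the quaternary C(CH3)(CH=CH2) carbon and the E-disubstituted alkene come from one Johnson–Claisen rearrangement (1,3-chirality transfer) of a dienyl carbinol, whose syn CH(OH)/CH(CH3) pair comes from a (Z)-crotylboration of (E)-3-methylpenta-2,4-dienal.
3. The E-trisubstituted alkene is joined by B-alkyl Suzuki–Miyaura coupling with a vinyl iodide (auxiliary-controlled methylation, then zirconium-catalysed carboalumination).
4. Ring order: the only ring is formed first (step 16, organocatalytic Michael addition/aldol condensation to (S)-4-methylcyclohex-2-enone). Two methyl conjugate additions build C6, and enolate triflation fixes the C1=C2 position. No ring is formed in the key step.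

Key step: step 23

Remark: read from the SMILES, the chain at C1 and the methyl at C5 are trans (1S,5S), and the route is planned for that isomer. Hex-5-ynoic acid, (E)-3-methylpent-2-en-4-yn-1-ol, both auxiliaries, (+)-Ipc2BOMe and 2-(diphenylphosphanyl)benzoic acid are taken as purchasable.

**Route**

Step 1
Reactants: 1 hex-5-ynoic acid; 2 (R)-4-benzyloxazolidin-2-one
Product: 4 (R)-4-benzyl-3-(hex-5-ynoyl)oxazolidin-2-one, via mixed anhydride 3 (not isolated)
Conditions: PivCl, Et3N, THF, −20 °C; then 2, LiCl, −20 °C → rt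
Reagents that add atoms: none
Why: Mixed-anhydride N-acylation of the oxazolidinone (LiCl/Et3N variant) attaches the auxiliary without touching the alkyne; no stereocentre is formed.

Step 2
Reactants: 4 (R)-4-benzyl-3-(hex-5-ynoyl)oxazolidin-2-one
Product: 6 (R)-4-benzyl-3-[(R)-2-methylhex-5-ynoyl]oxazolidin-2-one, via sodium enolate 5 (not isolated)
Conditions: NaHMDS, THF, −78 °C; then MeI, −78 °C
Reagents that add atoms: iodomethane (CI)
Why: Evans alkylation: the chelated (Z)-enolate is methylated on the face opposite to the benzyl group, which should set the (R) centre (later the CH(CH3) next to the isopropenyl group); the imide C–H is far more acidic than the alkyne C–H, and the minor diastereomer is removed by chromatography.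

Step 3
Reactants: 6 (R)-4-benzyl-3-[(R)-2-methylhex-5-ynoyl]oxazolidin-2-one
Product: 7 (R)-N-methoxy-N,2-dimethylhex-5-ynamide
Conditions: MeONHMe·HCl, AlMe3, CH2Cl2, 0 °C → rt; aq. HCl
Reagents that add atoms: N,O-dimethylhydroxylamine hydrochloride (CNOC.Cl)
Why: Aluminium-amide transamidation of the imide gives the Weinreb amide and releases the auxiliary without epimerising the α-centre.

Step 4
Reactants: 7 (R)-N-methoxy-N,2-dimethylhex-5-ynamide
Product: 8 (R)-3-methyloct-7-yn-2-one
Conditions: MeMgBr (2.2 equiv), THF, 0 °C; aq. NH4Cl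
Reagents that add atoms: methylmagnesium bromide (C[Mg]Br)
Why: Weinreb ketone synthesis: the chelated adduct stops at the methyl ketone, and the acetylide formed from the alkyne C–H is reprotonated on work-up.

Step 5
Reactants: 8 (R)-3-methyloct-7-yn-2-one
Product: 9 (R)-2,3-dimethylhept-1-en-6-yne
Conditions: Zn, CH2Br2, TiCl4, THF/CH2Cl2, 0 °C → rt
Reagents that add atoms: dibromomethane (BrCBr)
Why: Takai–Lombardo methylenation is non-basic, so the α-stereocentre of the ketone should not epimerise while the isopropenyl group is formed.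

Step 6
Reactants: 9 (R)-2,3-dimethylhept-1-en-6-yne
Product: 11 (1E,5R)-1-iodo-2,5,6-trimethylhepta-1,6-diene, via alkenylalane 10 (not isolated)
Conditions: AlMe3, Cp2ZrCl2 (cat.), CH2Cl2, 0 °C → rt; then I2, THF, −30 °C
Reagents that add atoms: trimethylaluminium (C[Al](C)C); iodine (II)
Why: Negishi zirconium-catalysed carboalumination adds methyl and aluminium syn across the terminal alkyne with methyl on the internal carbon, and iodinolysis with retention gives the (E)-iodide; the 1,1-disubstituted alkene should not react.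

Step 7
Reactants: 12 (E)-3-methylpent-2-en-4-yn-1-ol
Product: 13 (E)-3-methylpenta-2,4-dien-1-ol
Conditions: H2 (1 atm), Pd/CaCO3 poisoned with Pb(OAc)2 (Lindlar catalyst), quinoline, EtOAc, rt
Reagents that add atoms: none
Why: Lindlar semihydrogenation stops at the alkene, turning the terminal alkyne into the vinyl group and leaving the E-trisubstituted alkene untouched.

Step 8
Reactants: 13 (E)-3-methylpenta-2,4-dien-1-ol
Product: 14 (E)-3-methylpenta-2,4-dienal
Conditions: MnO2, CH2Cl2, rt; used at once in solution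
Reagents that add atoms: none
Why: MnO2 oxidises the allylic alcohol chemoselectively to the aldehyde without isomerising the E double bond.

Step 9
Reactants: 14 (E)-3-methylpenta-2,4-dienal
Product: 16 (3E,5R,6S)-3,6-dimethylocta-1,3,7-trien-5-ol, via diisopinocampheylborinate 15 (not isolated)
Conditions: cis-but-2-ene, KOt-Bu, n-BuLi, THF, −78 → −45 °C; (+)-Ipc2BOMe (from (−)-α-pinene), −78 °C; BF3·OEt2, then 14, −78 °C; then NaOH, H2O2, rt
Reagents that add atoms: cis-but-2-ene (C/C=C\C)
Why: Brown asymmetric crotylboration: the (Z)-crotylborane reacts through a closed chair transition state to give the syn pair, and the isopinocampheyl groups derived from (−)-α-pinene should direct attack to the Re face of the aldehyde, setting (5R,6S).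

Step 10
Reactants: 16 (3E,5R,6S)-3,6-dimethylocta-1,3,7-trien-5-ol
Product: 17 tert-butyl{[(3E,5R,6S)-3,6-dimethylocta-1,3,7-trien-5-yl]oxy}dimethylsilane
Conditions: TBSCl, imidazole, DMF, rt
Reagents that add atoms: tert-butyldimethylsilyl chloride (CC(C)(C)[Si](C)(C)Cl)
Why: Silylation masks the doubly allylic hydroxyl so that neither an O-borinate nor allylic ionisation interferes in the palladium step.

Step 11
Reactants: 17 tert-butyl{[(3E,5R,6S)-3,6-dimethylocta-1,3,7-trien-5-yl]oxy}dimethylsilane; 11 (1E,5R)-1-iodo-2,5,6-trimethylhepta-1,6-diene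
Product: 19 tert-butyldimethyl{[(3E,5R,6S,9E,13R)-3,6,10,13,14-pentamethylpentadeca-1,3,9,14-tetraen-5-yl]oxy}silane, via alkylborane 18 (not isolated)
Conditions: 9-BBN (1.1 equiv), THF, 0 °C → rt; then 11, PdCl2(dppf) (cat.), AsPh3, Cs2CO3, DMF/H2O, rt
Reagents that add atoms: none
Why: 9-BBN should add anti-Markovnikov to the isolated monosubstituted alkene faster than to the deactivated conjugated diene, and the B-alkyl Suzuki–Miyaura coupling joins the primary alkylborane to the vinyl iodide with retention of the E geometry.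

Step 12
Reactants: 19 tert-butyldimethyl{[(3E,5R,6S,9E,13R)-3,6,10,13,14-pentamethylpentadeca-1,3,9,14-tetraen-5-yl]oxy}silane
Product: 20 (3E,5R,6S,9E,13R)-3,6,10,13,14-pentamethylpentadeca-1,3,9,14-tetraen-5-ol
Conditions: TBAF, THF, rt
Reagents that add atoms: none
Why: Fluoride desilylation frees the allylic alcohol under non-acidic conditions that should not ionise it.

Step 13
Reactants: 20 (3E,5R,6S,9E,13R)-3,6,10,13,14-pentamethylpentadeca-1,3,9,14-tetraen-5-ol
Product: 22 ethyl (3S,4E,6S,9E,13R)-3-ethenyl-3,6,10,13,14-pentamethylpentadeca-4,9,14-trienoate, via ketene acetal 21 (not isolated)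
Conditions: MeC(OEt)3, EtCO2H (cat.), 140 °C, EtOH distilled off
Reagents that add atoms: triethyl orthoacetate (CC(OCC)(OCC)OCC)
Why: Johnson–Claisen rearrangement: the ketene acetal rearranges through a chair with the C6 side chain equatorial (enforced by the methyl cis to the carbinol carbon) and bonds on the face from which oxygen departs, so the (5R) carbinol should be transferred into the (S) quaternary carbon and a new E alkene.

Step 14
Reactants: 22 ethyl (3S,4E,6S,9E,13R)-3-ethenyl-3,6,10,13,14-pentamethylpentadeca-4,9,14-trienoate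
Product: 23 (3S,4E,6S,9E,13R)-3-ethenyl-3,6,10,13,14-pentamethylpentadeca-4,9,14-trien-1-ol
Conditions: LiAlH4, Et2O, 0 °C
Reagents that add atoms: none
Why: Hydride reduction of the ester gives the primary alcohol and leaves the five unactivated alkenes untouched.

Step 15
Reactants: 23 (3S,4E,6S,9E,13R)-3-ethenyl-3,6,10,13,14-pentamethylpentadeca-4,9,14-trien-1-ol
Product: 24 (3S,4E,6S,9E,13R)-1-bromo-3-ethenyl-3,6,10,13,14-pentamethylpentadeca-4,9,14-triene
Conditions: CBr4, PPh3, CH2Cl2, 0 °C
Reagents that add atoms: carbon tetrabromide (BrC(Br)(Br)Br)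
Why: Appel bromination converts the primary alcohol under neutral conditions with no cationic intermediate that could touch the alkenes.

Step 16
Reactants: 25 propanal; 26 but-3-en-2-one
Product: 28 (S)-4-methylcyclohex-2-en-1-one, via keto aldehyde 27 (not isolated)
Conditions: (R)-2-[methoxy(diphenyl)methyl]pyrrolidine (cat.), ethyl 3,4-dihydroxybenzoate (cat.), neat, 4 °C; then LiOH (0.2 equiv), i-PrOH, rt
Reagents that add atoms: none
Why: Enamine-catalysed Michael addition, in which the diarylmethyl group shields one face of the (E)-enamine so that the (R)-catalyst should give the (S) centre, followed by intramolecular aldol condensation that closes the ring.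

Step 17
Reactants: 28 (S)-4-methylcyclohex-2-en-1-one
Product: 29 trimethyl{[(3R,4S)-3,4-dimethylcyclohex-1-en-1-yl]oxy}silane
Conditions: MeMgBr, CuBr·SMe2 (cat.), TMSCl, DMPU, THF, −78 °C
Reagents that add atoms: methylmagnesium bromide (C[Mg]Br); chlorotrimethylsilane (C[Si](C)(C)Cl)
Why: Copper-catalysed conjugate addition with silyl trapping gives the regiodefined silyl enol ether; methyl should add trans to the C4 methyl, but this new centre is removed in the next step.

Step 18
Reactants: 29 trimethyl{[(3R,4S)-3,4-dimethylcyclohex-1-en-1-yl]oxy}silane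
Product: 30 (S)-3,4-dimethylcyclohex-2-en-1-one
Conditions: Pd(OAc)2 (cat.), O2 (1 atm), DMSO, rt
Reagents that add atoms: none
Why: Saegusa–Ito oxidation re-forms the enone regiospecifically through the palladium enolate and β-hydride elimination, under neutral conditions that leave the γ-stereocentre alone.

Step 19
Reactants: 30 (S)-3,4-dimethylcyclohex-2-en-1-one
Product: 32 (S)-3,3,4-trimethylcyclohex-1-en-1-yl trifluoromethanesulfonate, via lithium enolate 31 (not isolated)
Conditions: Me2CuLi (from MeLi, CuI), Et2O, 0 °C; then PhNTf2, THF, 0 °C → rt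
Reagents that add atoms: lithium dimethylcuprate ([Li+].C[Cu-]C); N-phenylbis(trifluoromethanesulfonimide) (O=S(=O)(N(c1ccccc1)S(=O)(=O)C(F)(F)F)C(F)(F)F)
Why: Gilman cuprate addition creates the gem-dimethyl carbon (not stereogenic) and a regiodefined enolate whose O-triflation fixes the double bond between the former carbonyl carbon and the CH next to C(CH3)2.

Step 20
Reactants: 32 (S)-3,3,4-trimethylcyclohex-1-en-1-yl trifluoromethanesulfonate
Product: 33 methyl (S)-3,3,4-trimethylcyclohex-1-ene-1-carboxylate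
Conditions: Pd(OAc)2 (cat.), PPh3, CO (1 atm), MeOH, Et3N, DMF, 50 °C
Reagents that add atoms: carbon monoxide ([C-]#[O+]); methanol (CO)
Why: Palladium-catalysed alkoxycarbonylation of the enol triflate installs the one-carbon unit that becomes the exocyclic methylene.

Step 21
Reactants: 33 methyl (S)-3,3,4-trimethylcyclohex-1-ene-1-carboxylate
Product: 34 [(S)-3,3,4-trimethylcyclohex-1-en-1-yl]methanol
Conditions: i-Bu2AlH, CH2Cl2, −78 °C; Rochelle salt
Reagents that add atoms: none
Why: 1,2-Reduction of the unsaturated ester by the aluminium hydride gives the allylic alcohol without conjugate reduction.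

Step 22
Reactants: 34 [(S)-3,3,4-trimethylcyclohex-1-en-1-yl]methanol
Product: 35 [(S)-3,3,4-trimethylcyclohex-1-en-1-yl]methyl 2-(diphenylphosphanyl)benzoate
Conditions: 2-(diphenylphosphanyl)benzoic acid, DCC, DMAP (cat.), CH2Cl2, rt
Reagents that add atoms: 2-(diphenylphosphanyl)benzoic acid (OC(=O)c1ccccc1P(c1ccccc1)c1ccccc1)
Why: Steglich esterification installs a leaving group that also carries the phosphane needed to direct copper in the key step.

Step 23
Reactants: 24 (3S,4E,6S,9E,13R)-1-bromo-3-ethenyl-3,6,10,13,14-pentamethylpentadeca-4,9,14-triene; 35 [(S)-3,3,4-trimethylcyclohex-1-en-1-yl]methyl 2-(diphenylphosphanyl)benzoate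
Product: 37 (2S,6S)-2-[(3S,4E,6S,9E,13R)-3-ethenyl-3,6,10,13,14-pentamethylpentadeca-4,9,14-trien-1-yl]-1,1,6-trimethyl-3-methylidenecyclohexane (CNP0186101.1), via Grignard reagent 36 (not isolated)
Conditions: 24, Mg, Et2O, reflux; then added slowly to 35, CuBr·SMe2 (0.5 equiv), Et2O, rt; aq. NH4Cl
Reagents that add atoms: none
Why: The phosphane of the ester binds copper, Grignard reagent 36 transmetalates to an alkylcopper species held next to the C1=C2 double bond, and loss of the benzoate with C–C bond formation at ring carbon C1 moves the double bond to the exocyclic C2=CH2 position; the closest known reaction type is the o-DPPB-directed copper-mediated SN2' substitution of allylic esters with Grignard reagents. No ring is closed. The new stereocentre at C1 is controlled by the ring: the chain should be delivered along the axial trajectory of the half-chair that keeps the C5 methyl equatorial, on the face opposite to that methyl and to the pseudoaxial methyl of C6, which gives the trans (1S,5S) relationship, whereas the cis isomer would need a twist-boat or a 1,3-diaxial chain/methyl contact. The step needs γ- over α-selectivity at a carbon flanked by a quaternary centre, which the intramolecular delivery from phosphane-bound copper should secure, and chemoselectivity for the allylic ester over the five unactivated alkenes of 36, which is inherent.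

**Compound list**

1 | hex-5-ynoic acid | C#CCCCC(=O)O | starting material
2 | (R)-4-benzyloxazolidin-2-one | O=C1N[C@H](Cc2ccccc2)CO1 | starting material
3 | hex-5-ynoic pivalic anhydride | C#CCCCC(=O)OC(=O)C(C)(C)C | intermediate
4 | (R)-4-benzyl-3-(hex-5-ynoyl)oxazolidin-2-one | C#CCCCC(=O)N1[C@H](Cc2ccccc2)COC1=O | intermediate
5 | sodium (Z)-enolate of 4 | C#CCC/C=C(\[O-])N1[C@H](Cc2ccccc2)COC1=O.[Na+] | intermediate
6 | (R)-4-benzyl-3-[(R)-2-methylhex-5-ynoyl]oxazolidin-2-one | C#CCC[C@@H](C)C(=O)N1[C@H](Cc2ccccc2)COC1=O | intermediate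
7 | (R)-N-methoxy-N,2-dimethylhex-5-ynamide | C#CCC[C@@H](C)C(=O)N(C)OC | intermediate
8 | (R)-3-methyloct-7-yn-2-one | C#CCC[C@@H](C)C(C)=O | intermediate
9 | (R)-2,3-dimethylhept-1-en-6-yne | C#CCC[C@@H](C)C(C)=C | intermediate
10 | dimethyl[(1E,5R)-2,5,6-trimethylhepta-1,6-dien-1-yl]alumane | C[Al](C)/C=C(\C)CC[C@@H](C)C(C)=C | intermediate
11 | (1E,5R)-1-iodo-2,5,6-trimethylhepta-1,6-diene | I/C=C(\C)CC[C@@H](C)C(C)=C | intermediate
12 | (E)-3-methylpent-2-en-4-yn-1-ol | C#C/C(C)=C/CO | starting material
13 | (E)-3-methylpenta-2,4-dien-1-ol | C=C/C(C)=C/CO | intermediate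
14 | (E)-3-methylpenta-2,4-dienal | C=C/C(C)=C/C=O | intermediate
15 | (3E,5R,6S)-3,6-dimethylocta-1,3,7-trien-5-yl diisopinocampheylborinate (Ipc from (−)-α-pinene) | C=C/C(C)=C/[C@H](OB([C@H]1C[C@H]2C[C@@H]([C@@H]1C)C2(C)C)[C@H]1C[C@H]2C[C@@H]([C@@H]1C)C2(C)C)[C@@H](C)C=C | intermediate
16 | (3E,5R,6S)-3,6-dimethylocta-1,3,7-trien-5-ol | C=C/C(C)=C/[C@H](O)[C@@H](C)C=C | intermediate
17 | tert-butyl{[(3E,5R,6S)-3,6-dimethylocta-1,3,7-trien-5-yl]oxy}dimethylsilane | C=C/C(C)=C/[C@H](O[Si](C)(C)C(C)(C)C)[C@@H](C)C=C | intermediate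
18 | 9-[(3S,4R,5E)-4-(tert-butyldimethylsilyloxy)-3,6-dimethylocta-5,7-dien-1-yl]-9-borabicyclo[3.3.1]nonane | C=C/C(C)=C/[C@H](O[Si](C)(C)C(C)(C)C)[C@@H](C)CCB1C2CCCC1CCC2 | intermediate
19 | tert-butyldimethyl{[(3E,5R,6S,9E,13R)-3,6,10,13,14-pentamethylpentadeca-1,3,9,14-tetraen-5-yl]oxy}silane | C=C/C(C)=C/[C@H](O[Si](C)(C)C(C)(C)C)[C@@H](C)CC/C=C(\C)CC[C@@H](C)C(C)=C | intermediate
20 | (3E,5R,6S,9E,13R)-3,6,10,13,14-pentamethylpentadeca-1,3,9,14-tetraen-5-ol | C=C/C(C)=C/[C@H](O)[C@@H](C)CC/C=C(\C)CC[C@@H](C)C(C)=C | intermediate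
21 | ethyl ketene acetal of 20 (1-ethoxyvinyl ether) | C=C(OCC)O[C@@H](/C=C(C)/C=C)[C@@H](C)CC/C=C(\C)CC[C@@H](C)C(C)=C | intermediate
22 | ethyl (3S,4E,6S,9E,13R)-3-ethenyl-3,6,10,13,14-pentamethylpentadeca-4,9,14-trienoate | C=C[C@@](C)(/C=C/[C@@H](C)CC/C=C(\C)CC[C@@H](C)C(=C)C)CC(=O)OCC | intermediate
23 | (3S,4E,6S,9E,13R)-3-ethenyl-3,6,10,13,14-pentamethylpentadeca-4,9,14-trien-1-ol | C=C[C@@](C)(/C=C/[C@@H](C)CC/C=C(\C)CC[C@@H](C)C(=C)C)CCO | intermediate
24 | (3S,4E,6S,9E,13R)-1-bromo-3-ethenyl-3,6,10,13,14-pentamethylpentadeca-4,9,14-triene | C=C[C@@](C)(/C=C/[C@@H](C)CC/C=C(\C)CC[C@@H](C)C(=C)C)CCBr | intermediate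
25 | propanal | CCC=O | starting material
26 | but-3-en-2-one | CC(=O)C=C | starting material
27 | (S)-2-methyl-5-oxohexanal | O=C[C@@H](C)CCC(C)=O | intermediate
28 | (S)-4-methylcyclohex-2-en-1-one | C[C@H]1CCC(=O)C=C1 | intermediate
29 | trimethyl{[(3R,4S)-3,4-dimethylcyclohex-1-en-1-yl]oxy}silane | C[C@H]1CCC(O[Si](C)(C)C)=C[C@@H]1C | intermediate
30 | (S)-3,4-dimethylcyclohex-2-en-1-one | C[C@H]1CCC(=O)C=C1C | intermediate
31 | lithium (S)-3,3,4-trimethylcyclohex-1-en-1-olate | C[C@H]1CCC([O-])=CC1(C)C.[Li+] | intermediate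
32 | (S)-3,3,4-trimethylcyclohex-1-en-1-yl trifluoromethanesulfonate | C[C@H]1CCC(OS(=O)(=O)C(F)(F)F)=CC1(C)C | intermediate
33 | methyl (S)-3,3,4-trimethylcyclohex-1-ene-1-carboxylate | C[C@H]1CCC(C(=O)OC)=CC1(C)C | intermediate
34 | [(S)-3,3,4-trimethylcyclohex-1-en-1-yl]methanol | C[C@H]1CCC(CO)=CC1(C)C | intermediate
35 | [(S)-3,3,4-trimethylcyclohex-1-en-1-yl]methyl 2-(diphenylphosphanyl)benzoate | C[C@H]1CCC(COC(=O)c2ccccc2P(c2ccccc2)c2ccccc2)=CC1(C)C | intermediate
36 | [(3S,4E,6S,9E,13R)-3-ethenyl-3,6,10,13,14-pentamethylpentadeca-4,9,14-trien-1-yl]magnesium bromide | C=C[C@@](C)(/C=C/[C@@H](C)CC/C=C(\C)CC[C@@H](C)C(=C)C)CC[Mg]Br | intermediate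
37 | (2S,6S)-2-[(3S,4E,6S,9E,13R)-3-ethenyl-3,6,10,13,14-pentamethylpentadeca-4,9,14-trien-1-yl]-1,1,6-trimethyl-3-methylidenecyclohexane (CNP0186101.1) | C=C[C@@](C)(/C=C/[C@@H](C)CC/C=C(\C)CC[C@@H](C)C(=C)C)CC[C@H]1C(=C)CC[C@H](C)C1(C)C | target

**Step count and risks**

Total step count: 23. Longest linear sequence: 12 steps (steps 1–6, 11–15, 23). The side branches are steps 7–10 and steps 16–22.

The final hydrocarbon cannot be freed from stereoisomers, so stereochemical purity has to be secured at 6, 16 and 28.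

Three steps most likely to fail:

1. Step 23. The alkylcopper species may attack the unhindered exocyclic CH2 instead of ring C1, which is flanked by the quaternary C6. Coupling may also be slow enough for the Grignard reagent to add to the ester carbonyl, or the facial selectivity at C1 may be poor. The fallback sets out from alcohol 23 and ring alcohol 34 and returns at target 37. Alcohol 23 would be oxidised (Dess–Martin periodinane, CH2Cl2) to (3S,4E,6S,9E,13R)-3-ethenyl-3,6,10,13,14-pentamethylpentadeca-4,9,14-trienal F1, and 34 would be converted (CBr4, PPh3) into (S)-1-(bromomethyl)-3,3,4-trimethylcyclohex-1-ene F2. CrCl2 in THF (Nozaki–Hiyama allylation) would turn F2 into an allylchromium reagent that adds to F1 through its ring carbon in a closed six-membered transition state, along the same axial trajectory. This forms the same ring C1–chain bond and the exocyclic methylene, giving the homoallylic alcohol (3S,4E,6S,9E,13R)-3-ethenyl-3,6,10,13,14-pentamethyl-1-[(1S,3S)-2,2,3-trimethyl-6-methylidenecyclohexyl]pentadeca-4,9,14-trien-1-ol F3, in which either configuration of the carbinol carbon serves. Xanthate formation (NaH, CS2, then MeI) would give the O-alkyl S-methyl dithiocarbonate F4, and Barton–McCombie deoxygenation (Bu3SnH, AIBN, toluene, 80 °C) would give 37. The secondary radical has no alkene placed for a fast cyclisation.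

2. Step 13. At 140 °C with acid, the doubly allylic alcohol may ionise or eliminate faster than the hindered rearrangement to a quaternary carbon proceeds. The fallback sets out from alcohol 20 and returns at alcohol 23. Acetylation (Ac2O, pyridine, DMAP) would give the acetate F5. LDA, TMSCl, Et3N in THF at −78 °C would give the silyl ketene acetal F6, which on warming should rearrange (Ireland–Claisen, same chair and same chirality transfer) to the trimethylsilyl ester F7. Work-up hydrolyses F7 to (3S,4E,6S,9E,13R)-3-ethenyl-3,6,10,13,14-pentamethylpentadeca-4,9,14-trienoic acid F8, and LiAlH4 reduces F8 to 23.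

3. Step 11. 9-BBN may also hydroborate the terminal double bond of the conjugated diene, or add twice, so that the coupling gives mixtures. The fallback sets out from enynol 12 and returns at alcohol 20, carrying the future vinyl group as a silylated alkyne.
   - Treatment of 12 with EtMgBr (2.2 equiv) and TMSCl would give the O,C-bis(trimethylsilyl) compound F9, which loses its O-silyl group on acidic work-up to give (E)-3-methyl-5-(trimethylsilyl)pent-2-en-4-yn-1-ol F10.
   - MnO2 would give (E)-3-methyl-5-(trimethylsilyl)pent-2-en-4-ynal F11.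
   - The crotylboration of step 9 would proceed through the diisopinocampheylborinate F12 to (3S,4R,5E)-3,6-dimethyl-8-(trimethylsilyl)octa-1,5-dien-7-yn-4-ol F13.
   - TBSCl and imidazole would give the silyl ether F14.
   - 9-BBN, which now meets only one reactive alkene, would give the alkylborane F15, and coupling with 11 as in step 11 would give the bis-silylated tetraenyne F16.
   - TBAF would remove both silyl groups to give (3E,5R,6S,9E,13R)-3,6,10,13,14-pentamethylpentadeca-3,9,14-trien-1-yn-5-ol F17.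
   - Lindlar semihydrogenation as in step 7 would give 20.

**Further compounds**

F1 | step 23 | (3S,4E,6S,9E,13R)-3-ethenyl-3,6,10,13,14-pentamethylpentadeca-4,9,14-trienal | C=C[C@@](C)(/C=C/[C@@H](C)CC/C=C(\C)CC[C@@H](C)C(=C)C)CC=O
F2 | step 23 | (S)-1-(bromomethyl)-3,3,4-trimethylcyclohex-1-ene | C[C@H]1CCC(CBr)=CC1(C)C
F3 | step 23 | (3S,4E,6S,9E,13R)-3-ethenyl-3,6,10,13,14-pentamethyl-1-[(1S,3S)-2,2,3-trimethyl-6-methylidenecyclohexyl]pentadeca-4,9,14-trien-1-ol (both carbinol epimers) | C=C[C@@](C)(/C=C/[C@@H](C)CC/C=C(\C)CC[C@@H](C)C(=C)C)CC(O)[C@H]1C(=C)CC[C@H](C)C1(C)C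
F4 | step 23 | O-alkyl S-methyl dithiocarbonate (xanthate) of F3 | C=C[C@@](C)(/C=C/[C@@H](C)CC/C=C(\C)CC[C@@H](C)C(=C)C)CC(OC(=S)SC)[C@H]1C(=C)CC[C@H](C)C1(C)C
F5 | step 13 | (3E,5R,6S,9E,13R)-3,6,10,13,14-pentamethylpentadeca-1,3,9,14-tetraen-5-yl acetate | C=C/C(C)=C/[C@H](OC(C)=O)[C@@H](C)CC/C=C(\C)CC[C@@H](C)C(C)=C
F6 | step 13 | trimethylsilyl ketene acetal of F5 | C=C(O[Si](C)(C)C)O[C@@H](/C=C(C)/C=C)[C@@H](C)CC/C=C(\C)CC[C@@H](C)C(C)=C
F7 | step 13 | trimethylsilyl (3S,4E,6S,9E,13R)-3-ethenyl-3,6,10,13,14-pentamethylpentadeca-4,9,14-trienoate | C=C[C@@](C)(/C=C/[C@@H](C)CC/C=C(\C)CC[C@@H](C)C(=C)C)CC(=O)O[Si](C)(C)C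
F8 | step 13 | (3S,4E,6S,9E,13R)-3-ethenyl-3,6,10,13,14-pentamethylpentadeca-4,9,14-trienoic acid | C=C[C@@](C)(/C=C/[C@@H](C)CC/C=C(\C)CC[C@@H](C)C(=C)C)CC(=O)O
F9 | step 11 | trimethyl{[(E)-3-methyl-5-(trimethylsilyl)pent-2-en-4-yn-1-yl]oxy}silane | C[Si](C)(C)C#C/C(C)=C/CO[Si](C)(C)C
F10 | step 11 | (E)-3-methyl-5-(trimethylsilyl)pent-2-en-4-yn-1-ol | C[Si](C)(C)C#C/C(C)=C/CO
F11 | step 11 | (E)-3-methyl-5-(trimethylsilyl)pent-2-en-4-ynal | C[Si](C)(C)C#C/C(C)=C/C=O
F12 | step 11 | diisopinocampheylborinate of F13 (Ipc from (−)-α-pinene) | C[Si](C)(C)C#C/C(C)=C/[C@H](OB([C@H]1C[C@H]2C[C@@H]([C@@H]1C)C2(C)C)[C@H]1C[C@H]2C[C@@H]([C@@H]1C)C2(C)C)[C@@H](C)C=C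
F13 | step 11 | (3S,4R,5E)-3,6-dimethyl-8-(trimethylsilyl)octa-1,5-dien-7-yn-4-ol | C[Si](C)(C)C#C/C(C)=C/[C@H](O)[C@@H](C)C=C
F14 | step 11 | tert-butyldimethylsilyl ether of F13 | C[Si](C)(C)C#C/C(C)=C/[C@H](O[Si](C)(C)C(C)(C)C)[C@@H](C)C=C
F15 | step 11 | 9-alkyl-9-borabicyclo[3.3.1]nonane from F14 | C[Si](C)(C)C#C/C(C)=C/[C@H](O[Si](C)(C)C(C)(C)C)[C@@H](C)CCB1C2CCCC1CCC2
F16 | step 11 | tert-butyldimethyl{[(3E,5R,6S,9E,13R)-3,6,10,13,14-pentamethyl-1-(trimethylsilyl)pentadeca-3,9,14-trien-1-yn-5-yl]oxy}silane | C[Si](C)(C)C#C/C(C)=C/[C@H](O[Si](C)(C)C(C)(C)C)[C@@H](C)CC/C=C(\C)CC[C@@H](C)C(C)=C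
F17 | step 11 | (3E,5R,6S,9E,13R)-3,6,10,13,14-pentamethylpentadeca-3,9,14-trien-1-yn-5-ol | C#C/C(C)=C/[C@H](O)[C@@H](C)CC/C=C(\C)CC[C@@H](C)C(C)=C
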